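**Strategy.** Ring C is cut across O1–C2 and C3–C4, the two bonds on either side of the C2–C3 unit, which is styrene. C4 then belongs to a ring A salicylaldehyde, already at an oxidation level that leads to the ketone. One catalytic, enantioselective oxa-[4+2] cycloaddition of the derived 4-methoxy ortho-quinone methide with styrene closes ring C, makes both bonds and sets C2. The precursor is a hexasubstituted ring A aldehyde carrying both C-benzyl groups and six benzyl ethers, whose only free hydroxyl (future C8a–O1) is ortho to the formyl group. It arises without selective protection because the last formylation is directed by that phenol.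

Key step: step 10

Remark on the chemistry: the sense of induction of the chiral acid in step 10 cannot be predicted reliably, so the catalyst enantiomer is chosen to deliver (2S)-19; compounds 1, 3, 7 and 8 are assumed to be catalogue chemicals.

Abbreviations used in names: Bn = benzyl; group S = 2-(benzyloxy)benzyl; group L = 2-(benzyloxy)-5-{2-(benzyloxy)-5-[2-(benzyloxy)benzyl]benzyl}benzyl.

**Ring A building block**

Step 1
Reactants: 1 3,5-bis(benzyloxy)phenol
Product: 2 2,6-bis(benzyloxy)-4-hydroxybenzaldehyde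
Conditions: POCl3, DMF, MeCN, 0 °C to rt; then H2O, 40 °C; any chelated ortho-formyl isomer removed by crystallisation or chromatography
Reagents that add atoms: N,N-dimethylformamide, CN(C)C=O; water, O
Why: Vilsmeier–Haack formylation of a 3,5-dialkoxyphenol is known to go mainly para to the free hydroxyl, and in symmetric 1 that carbon is the single position flanked by both benzyl ethers, so the carbon that becomes the C6 substituent is placed where no later differentiation of oxygens is needed.

Step 2
Reactants: 2 2,6-bis(benzyloxy)-4-hydroxybenzaldehyde; 3 1-(benzyloxy)-2-bromobenzene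
Product: 5 racemic [2,6-bis(benzyloxy)-4-hydroxyphenyl][2-(benzyloxy)phenyl]methanol, via arylmagnesium bromide 4 (not isolated)
Conditions: 3 (3.5 equiv), Mg, THF, reflux; then 2, THF, 0 °C to 50 °C; aq. NH4Cl; crude product used at once
Reagents that add atoms: none
Why: Grignard addition to the aldehyde, in which the first equivalent of 4 only deprotonates the phenol and the excess adds to the carbonyl group chelated by an ortho benzyloxy group; the new carbinol centre is racemic and is removed in step 3.

Step 3
Reactants: 5 racemic [2,6-bis(benzyloxy)-4-hydroxyphenyl][2-(benzyloxy)phenyl]methanol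
Product: 6 3,5-bis(benzyloxy)-4-[2-(benzyloxy)benzyl]phenol
Conditions: Et3SiH (5 equiv), TFA, CH2Cl2, −20 to 0 °C, slow addition of 5
Reagents that add atoms: none
Why: Ionic hydrogenation, in which the doubly benzylic alcohol ionises to a cation stabilised by three ring oxygens (a protonated para-quinone methide) that takes hydride from the excess silane in preference to alkylating another ring, while aryl benzyl ethers survive cold TFA.

**Side chain (group L as its aldehyde)**

Step 4
Reactants: 7 1-(benzyloxy)-2-(bromomethyl)benzene; 8 [4-(benzyloxy)-3-formylphenyl]boronic acid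
Product: 9 2-(benzyloxy)-5-[2-(benzyloxy)benzyl]benzaldehyde
Conditions: Pd(PPh3)4 (3 mol%), K2CO3, toluene/EtOH/H2O, 80 °C
Reagents that add atoms: none
Why: Suzuki–Miyaura coupling of a benzylic bromide with an arylboronic acid forms the diarylmethane bond under mild base that leaves the aldehyde and the benzyl ethers untouched.

Step 5
Reactants: 9 2-(benzyloxy)-5-[2-(benzyloxy)benzyl]benzaldehyde
Product: 10 {2-(benzyloxy)-5-[2-(benzyloxy)benzyl]phenyl}methanol
Conditions: NaBH4, THF/MeOH, 0 °C
Reagents that add atoms: none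
Why: Borohydride reduction of an aryl aldehyde to the benzylic alcohol, selective in the presence of aryl ethers.

Step 6
Reactants: 10 {2-(benzyloxy)-5-[2-(benzyloxy)benzyl]phenyl}methanol
Product: 11 1-(benzyloxy)-4-[2-(benzyloxy)benzyl]-2-(bromomethyl)benzene
Conditions: CBr4, PPh3, CH2Cl2, 0 °C
Reagents that add atoms: tetrabromomethane, BrC(Br)(Br)Br
Why: Appel bromination converts the primary benzylic alcohol into the bromide under neutral conditions, avoiding HBr that could attack the benzyl ethers.

Step 7
Reactants: 11 1-(benzyloxy)-4-[2-(benzyloxy)benzyl]-2-(bromomethyl)benzene; 8 [4-(benzyloxy)-3-formylphenyl]boronic acid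
Product: 12 2-(benzyloxy)-5-{2-(benzyloxy)-5-[2-(benzyloxy)benzyl]benzyl}benzaldehyde
Conditions: Pd(PPh3)4 (3 mol%), K2CO3, toluene/EtOH/H2O, 80 °C
Reagents that add atoms: none
Why: A second Suzuki–Miyaura benzyl–aryl coupling with the same boronic acid extends the chain by one ring and regenerates an aldehyde as the handle for attachment to ring A.

**Assembly of the precursor**

Step 8
Reactants: 6 3,5-bis(benzyloxy)-4-[2-(benzyloxy)benzyl]phenol; 12 2-(benzyloxy)-5-{2-(benzyloxy)-5-[2-(benzyloxy)benzyl]benzyl}benzaldehyde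
Product: 14 3,5-bis(benzyloxy)-2-L-4-S-phenol, via benzodioxaborin 13 (not isolated)
Conditions: PhB(OH)2 (1.2 equiv), EtCO2H (cat.), toluene, reflux, Dean–Stark; then solvent exchange, Et3SiH (5 equiv), TFA, CH2Cl2, 0 °C; aqueous work-up
Reagents that add atoms: none
Why: Boronic acid templated ortho-hydroxyalkylation of a phenol with an aldehyde (Nagata reaction) ties the phenol oxygen and the aldehyde to one boron, so attack occurs once and only ortho (the two ortho carbons of 6 are equivalent and para is blocked), and ionic hydrogenation of the doubly benzylic C–O bond of 13 then gives the diarylmethane while work-up frees the phenol.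

Step 9
Reactants: 14 3,5-bis(benzyloxy)-2-L-4-S-phenol
Product: 15 4,6-bis(benzyloxy)-2-hydroxy-3-L-5-S-benzaldehyde
Conditions: MgCl2, Et3N, (CH2O)n, THF, reflux; dilute aq. HCl work-up
Reagents that add atoms: paraformaldehyde (as formaldehyde), C=O
Why: Magnesium phenoxide mediated ortho-formylation (Casnati–Skattebøl reaction) delivers formaldehyde within the magnesium chelate to the one remaining ring carbon, which is ortho to the hydroxyl, and a second formaldehyde oxidises the hydroxymethyl stage to the aldehyde, so the free hydroxyl of 15 is necessarily the one next to the formyl group.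

**Key step and end game**

Step 10
Reactants: 15 4,6-bis(benzyloxy)-2-hydroxy-3-L-5-S-benzaldehyde; 16 styrene
Product: 19 (2S)-5,7-bis(benzyloxy)-4-methoxy-2-phenyl-6-S-8-L-chromane (mixture of C4 epimers), via dimethyl acetal 17 (not isolated), via oxocarbenium ion 18 (not isolated)
Conditions: 16 (5 equiv), HC(OMe)3 (3 equiv), 3,3'-bis(2,4,6-triisopropylphenyl)-1,1'-binaphthyl-2,2'-diyl N-triflylphosphoramide (10 mol%) of the handedness required for 2S, 5 Å MS, toluene, 0 °C to rt
Reagents that add atoms: trimethyl orthoformate, COC(OC)OC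
Why: Proposed new method: trimethyl orthoformate turns the aldehyde into dimethyl acetal 17, which the chiral acid ionises to the O-methyl oxocarbenium ion 18, the protonated form of a 4-methoxy ortho-quinone methide that is stabilised by the oxygens at C5, C7 and C8a and stays ion-paired with the chiral anion through the C8a–OH···O=P hydrogen bond. The CH2 terminus of styrene attacks C4 and the benzylic cation developing at C2 is captured by the C8a oxygen, so ring C closes by an asynchronous inverse-electron-demand oxa-[4+2] cycloaddition (heterodiene O1–C8a–C4a–C4 plus dienophile C2–C3) that forms C3–C4 and O1–C2 in one operation. The closest known reactions are the achiral acid-promoted three-component synthesis of 4-alkoxychromans from salicylaldehydes, orthoformates and alkenes and the chiral phosphoric acid catalysed [4+2] of ortho-quinone methides with styrenes; their merger into an enantioselective 4-alkoxy variant is the untested part. C2 should be set by catalyst control so that phenyl ends up 2S, whereas C4 forms without control as an epimer mixture that is erased in step 12. Regiochemistry (phenyl on the carbon bonded to oxygen) follows from styrene polarisation, and the identity of O1 is secured by the substrate because the C8a hydroxyl is the only free phenol while the C5 oxygen is benzylated. The pendant benzyloxyarenes are weaker nucleophiles than styrene in excess and cannot reach C4 intramolecularly for geometric reasons.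

Step 11
Reactants: 19 (2S)-5,7-bis(benzyloxy)-4-methoxy-2-phenyl-6-S-8-L-chromane
Product: 20 (2S)-5,7-bis(benzyloxy)-2-phenyl-6-S-8-L-chroman-4-ol (mixture of C4 epimers)
Conditions: 0.5 M aq. HCl, THF, 0 °C to rt, dilute
Reagents that add atoms: water, O
Why: SN1 solvolysis in which the C4 methyl ether ionises under mild acid to the benzylic cation stabilised by the oxygens at C5, C7 and O1 and is captured by water present in large excess, which disfavours elimination to the flav-3-ene; C2 is not involved and both C4 epimers are carried on.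

Step 12
Reactants: 20 (2S)-5,7-bis(benzyloxy)-2-phenyl-6-S-8-L-chroman-4-ol
Product: 21 (2S)-5,7-bis(benzyloxy)-2-phenyl-6-S-8-L-chroman-4-one
Conditions: Dess–Martin periodinane, NaHCO3, CH2Cl2, 0 °C to rt
Reagents that add atoms: none
Why: Dess–Martin oxidation of the secondary benzylic alcohol under bicarbonate buffering gives the ketone without acid or strong base, so the C4 epimers converge and the C2 centre, which could only scramble by base-induced ring opening to the chalcone, is kept.

Step 13
Reactants: 21 (2S)-5,7-bis(benzyloxy)-2-phenyl-6-S-8-L-chroman-4-one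
Product: 22 sarmentosumin A, (2S)-5,7-dihydroxy-6-(2-hydroxybenzyl)-8-{2-hydroxy-5-[2-hydroxy-5-(2-hydroxybenzyl)benzyl]benzyl}-2-phenylchroman-4-one
Conditions: H2 (1 atm), Pd/C (10%), EtOAc/MeOH, rt, stopped at full debenzylation
Reagents that add atoms: none
Why: Catalytic hydrogenolysis cleaves all six aryl benzyl ethers under neutral conditions in which the flavanone does not open to the chalcone, and it is stopped before the slower hydrogenolysis of the C2–O1 bond or reduction of the carbonyl sets in.

**Compound list**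

1 | 3,5-bis(benzyloxy)phenol | Oc1cc(OCc2ccccc2)cc(OCc2ccccc2)c1 | starting material
2 | 2,6-bis(benzyloxy)-4-hydroxybenzaldehyde | O=Cc1c(OCc2ccccc2)cc(O)cc1OCc1ccccc1 | intermediate
3 | 1-(benzyloxy)-2-bromobenzene | Brc1ccccc1OCc1ccccc1 | starting material
4 | [2-(benzyloxy)phenyl]magnesium bromide | Br[Mg]c1ccccc1OCc1ccccc1 | intermediate
5 | racemic [2,6-bis(benzyloxy)-4-hydroxyphenyl][2-(benzyloxy)phenyl]methanol | OC(c1ccccc1OCc1ccccc1)c1c(OCc2ccccc2)cc(O)cc1OCc1ccccc1 | intermediate
6 | 3,5-bis(benzyloxy)-4-[2-(benzyloxy)benzyl]phenol | Oc1cc(OCc2ccccc2)c(Cc2ccccc2OCc2ccccc2)c(OCc2ccccc2)c1 | intermediate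
7 | 1-(benzyloxy)-2-(bromomethyl)benzene | BrCc1ccccc1OCc1ccccc1 | starting material
8 | [4-(benzyloxy)-3-formylphenyl]boronic acid | O=Cc1cc(B(O)O)ccc1OCc1ccccc1 | starting material
9 | 2-(benzyloxy)-5-[2-(benzyloxy)benzyl]benzaldehyde | O=Cc1cc(Cc2ccccc2OCc2ccccc2)ccc1OCc1ccccc1 | intermediate
10 | {2-(benzyloxy)-5-[2-(benzyloxy)benzyl]phenyl}methanol | OCc1cc(Cc2ccccc2OCc2ccccc2)ccc1OCc1ccccc1 | intermediate
11 | 1-(benzyloxy)-4-[2-(benzyloxy)benzyl]-2-(bromomethyl)benzene | BrCc1cc(Cc2ccccc2OCc2ccccc2)ccc1OCc1ccccc1 | intermediate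
12 | 2-(benzyloxy)-5-{2-(benzyloxy)-5-[2-(benzyloxy)benzyl]benzyl}benzaldehyde | O=Cc1cc(Cc2cc(Cc3ccccc3OCc3ccccc3)ccc2OCc2ccccc2)ccc1OCc1ccccc1 | intermediate
13 | racemic 4-{2-(benzyloxy)-5-{2-(benzyloxy)-5-[2-(benzyloxy)benzyl]benzyl}phenyl}-5,7-bis(benzyloxy)-6-[2-(benzyloxy)benzyl]-2-phenyl-4H-1,3,2-benzodioxaborin | c1ccccc1B1Oc2cc(OCc3ccccc3)c(Cc3ccccc3OCc3ccccc3)c(OCc3ccccc3)c2C(c2cc(Cc3cc(Cc4ccccc4OCc4ccccc4)ccc3OCc3ccccc3)ccc2OCc2ccccc2)O1 | intermediate
14 | 3,5-bis(benzyloxy)-2-L-4-S-phenol | Oc1cc(OCc2ccccc2)c(Cc2ccccc2OCc2ccccc2)c(OCc2ccccc2)c1Cc1cc(Cc2cc(Cc3ccccc3OCc3ccccc3)ccc2OCc2ccccc2)ccc1OCc1ccccc1 | intermediate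
15 | 4,6-bis(benzyloxy)-2-hydroxy-3-L-5-S-benzaldehyde (precursor of the key step) | O=Cc1c(O)c(Cc2cc(Cc3cc(Cc4ccccc4OCc4ccccc4)ccc3OCc3ccccc3)ccc2OCc2ccccc2)c(OCc2ccccc2)c(Cc2ccccc2OCc2ccccc2)c1OCc1ccccc1 | intermediate
16 | styrene | C=Cc1ccccc1 | starting material
17 | dimethyl acetal of 15 | COC(OC)c1c(O)c(Cc2cc(Cc3cc(Cc4ccccc4OCc4ccccc4)ccc3OCc3ccccc3)ccc2OCc2ccccc2)c(OCc2ccccc2)c(Cc2ccccc2OCc2ccccc2)c1OCc1ccccc1 | intermediate
18 | (E)-O-methyl oxocarbenium ion (protonated 4-methoxy ortho-quinone methide), ion-paired with the catalyst anion | C/[O+]=C/c1c(O)c(Cc2cc(Cc3cc(Cc4ccccc4OCc4ccccc4)ccc3OCc3ccccc3)ccc2OCc2ccccc2)c(OCc2ccccc2)c(Cc2ccccc2OCc2ccccc2)c1OCc1ccccc1 | intermediate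
19 | (2S)-5,7-bis(benzyloxy)-4-methoxy-2-phenyl-6-S-8-L-chromane, C4 epimer mixture | COC1C[C@@H](c2ccccc2)Oc2c(Cc3cc(Cc4cc(Cc5ccccc5OCc5ccccc5)ccc4OCc4ccccc4)ccc3OCc3ccccc3)c(OCc3ccccc3)c(Cc3ccccc3OCc3ccccc3)c(OCc3ccccc3)c21 | intermediate
20 | (2S)-5,7-bis(benzyloxy)-2-phenyl-6-S-8-L-chroman-4-ol, C4 epimer mixture | OC1C[C@@H](c2ccccc2)Oc2c(Cc3cc(Cc4cc(Cc5ccccc5OCc5ccccc5)ccc4OCc4ccccc4)ccc3OCc3ccccc3)c(OCc3ccccc3)c(Cc3ccccc3OCc3ccccc3)c(OCc3ccccc3)c21 | intermediate
21 | (2S)-5,7-bis(benzyloxy)-2-phenyl-6-S-8-L-chroman-4-one | O=C1C[C@@H](c2ccccc2)Oc2c(Cc3cc(Cc4cc(Cc5ccccc5OCc5ccccc5)ccc4OCc4ccccc4)ccc3OCc3ccccc3)c(OCc3ccccc3)c(Cc3ccccc3OCc3ccccc3)c(OCc3ccccc3)c21 | intermediate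
22 | sarmentosumin A | O=C1C[C@@H](c2ccccc2)Oc2c(Cc3cc(Cc4cc(Cc5ccccc5O)ccc4O)ccc3O)c(O)c(Cc3ccccc3O)c(O)c21 | target

**Step count and risks**

Total step count: 13. Longest linear sequence: 10 steps (steps 4, 5, 6, 7, 8, 9, 10, 11, 12, 13).

Steps most likely to fail:

1. Step 10 (bears the new-method label). The triply donor-stabilised oxocarbenium ion may be too weak an electrophile for styrene, the loosely bound counter-anion may give poor facial selectivity, or the product may re-ionise at C4 under the acid. The fallback uses known chemistry, sets out from 15 and returns at 21. Compound 15, styrene 16 and trimethyl orthoformate are combined under an achiral acid such as Sc(OTf)3 in CH2Cl2, the established three-component chroman synthesis, to give the racemic 4-methoxy-2-phenylchromane F1. Hydrolysis as in step 11 gives the racemic chroman-4-ol F2, and Dess–Martin oxidation as in step 12 gives the racemic chroman-4-one F3. Kinetic resolution by asymmetric transfer hydrogenation with RuCl(p-cymene)[(R,R)-TsDPEN] (or its mirror image, whichever consumes the 2R ketone) and HCO2H/Et3N should reduce the 2R enantiomer to the (2R,4R)-cis-chroman-4-ol F4. F4 is separated, and the unreacted 2S ketone is compound 21.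

2. Step 8. The templated condensation may stall at the hindered ortho carbon with an electron-rich aldehyde, or the benzylic cation may be captured by a second phenol ring during ionic hydrogenation. The fallback sets out from 12 (with 6) and returns at 14. Aldehyde 12 is reduced with NaBH4 to the side-chain benzylic alcohol F5. F5 then alkylates an excess of phenol 6 under catalytic Sc(OTf)3 in CH2Cl2, a Friedel–Crafts benzylation through the ortho-alkoxybenzyl cation. The blocked para position and the equivalence of the two ortho carbons of 6 leave 14 as the only monoalkylation product.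

3. Step 13. Over-reduction (hydrogenolytic opening of the benzylic C2–O1 bond or reduction of the C4 carbonyl) or incomplete cleavage of the hindered ethers may occur. The fallback sets out from 21 and returns at 22. The six benzyl ethers are cleaved without any reducing agent by BCl3 with pentamethylbenzene as cation scavenger in CH2Cl2 at −78 °C, giving sarmentosumin A 22 directly; no further compound arises (F0).

Further compounds
F1 | step 10 | racemic 5,7-bis(benzyloxy)-4-methoxy-2-phenyl-6-S-8-L-chromane | COC1CC(c2ccccc2)Oc2c(Cc3cc(Cc4cc(Cc5ccccc5OCc5ccccc5)ccc4OCc4ccccc4)ccc3OCc3ccccc3)c(OCc3ccccc3)c(Cc3ccccc3OCc3ccccc3)c(OCc3ccccc3)c21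
F2 | step 10 | racemic 5,7-bis(benzyloxy)-2-phenyl-6-S-8-L-chroman-4-ol | OC1CC(c2ccccc2)Oc2c(Cc3cc(Cc4cc(Cc5ccccc5OCc5ccccc5)ccc4OCc4ccccc4)ccc3OCc3ccccc3)c(OCc3ccccc3)c(Cc3ccccc3OCc3ccccc3)c(OCc3ccccc3)c21
F3 | step 10 | racemic 5,7-bis(benzyloxy)-2-phenyl-6-S-8-L-chroman-4-one | O=C1CC(c2ccccc2)Oc2c(Cc3cc(Cc4cc(Cc5ccccc5OCc5ccccc5)ccc4OCc4ccccc4)ccc3OCc3ccccc3)c(OCc3ccccc3)c(Cc3ccccc3OCc3ccccc3)c(OCc3ccccc3)c21
F4 | step 10 | (2R,4R)-5,7-bis(benzyloxy)-2-phenyl-6-S-8-L-chroman-4-ol (2,4-cis) | O[C@@H]1C[C@H](c2ccccc2)Oc2c(Cc3cc(Cc4cc(Cc5ccccc5OCc5ccccc5)ccc4OCc4ccccc4)ccc3OCc3ccccc3)c(OCc3ccccc3)c(Cc3ccccc3OCc3ccccc3)c(OCc3ccccc3)c21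
F5 | step 8 | {2-(benzyloxy)-5-{2-(benzyloxy)-5-[2-(benzyloxy)benzyl]benzyl}phenyl}methanol | OCc1cc(Cc2cc(Cc3ccccc3OCc3ccccc3)ccc2OCc2ccccc2)ccc1OCc1ccccc1
F0 | step 13 | none | none
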